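**Retrosynthetic overview**

1. The ten-membered carbocycle is closed last, by ring-closing metathesis at C3=C4, on a seco triene that already carries the C6 chloride (SN2 on a 6R alcohol), the butanolide and both acetates.
2. C5–C6 comes from an aqueous indium butadien-2-ylation of the C6 lactol carbon, C2–C3 from vinyl Grignard addition to the C2 aldehyde, and 11-OH from a Rubottom oxidation.
3. The cyclohexenone (C1, C14, C13, C12, C11, C10) comes from a type 2 intramolecular Diels–Alder reaction of the diene C14=C13–C12(O)=C11 with the E-enal C10=C1(CH3)–C2HO. The enabling feature is that the tertiary C8 hydroxyl lies three bonds from C10, so one silicon atom can bridge O8 and the C12 oxygen (temporary eight-membered silaketal ring); the C15 methyl on C1, cis to C9, locks the C9–C10 rotamer by A(1,3) strain.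
4. C6–C10 with the C7 and C9 stereocentres are bought as L-arabinose (sugar C1–C5); C8 and C17 come from a propanoate aldol on its 3-ulose; every other stereocentre is relayed from these.
5. Ring order: furanose (bought, temporary) → cyclohexenone (with the temporary silaketal ring) → butanolide → ten-membered ring.

Key step: step 8

Remark on numbering: briarane numbering is used. C1 is the quaternary ring-fusion carbon (CH3 = C15), C2–C9 run round the ten-membered ring, C10 is the ring-fusion CH, C11–C14 complete the cyclohexenone (CH3 on C11 = C20), C16 is the exo-methylene carbon, and C17/C18/C19 are the lactone CH, its methyl and its carbonyl.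
Remark on C17: the aldol of step 3 may deliver both C17 epimers; the 17R epimer is drawn throughout and C17 is equilibrated at the lactone stage (step 16).
Remark on C11: it is drawn as the cycloaddition should deliver it and becomes trigonal in step 10.

**Route**

Step 1
Reactants: 1 L-arabinose
Product: 3 5-O-TBDPS-1,2-O-isopropylidene-β-L-arabinofuranose, via 5-O-TBDPS-L-arabinofuranose 2 (not isolated)
Conditions: TBDPSCl, imidazole, DMF, 0 °C to rt; then 2,2-dimethoxypropane, acetone, cat. CSA, rt
Reagents that add atoms: tert-butylchlorodiphenylsilane CC(C)(C)[Si](Cl)(c1ccccc1)c1ccccc1; 2,2-dimethoxypropane COC(C)(C)OC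
Why: Silylation of the only primary hydroxyl should trap the furanose form and acid-catalysed ketalisation should then tie the cis-1,2-diol as the acetonide, leaving O3 alone free; no stereocentre is touched, and C7 and C9 of the target (sugar C2 and C4) are bought here.

Step 2
Reactants: 3 5-O-TBDPS-1,2-O-isopropylidene-β-L-arabinofuranose
Product: 4 5-O-TBDPS-1,2-O-isopropylidene-β-L-threo-pentofuranos-3-ulose
Conditions: Dess–Martin periodinane, CH2Cl2, rt
Reagents that add atoms: none
Why: Dess–Martin oxidation of the single free secondary alcohol should give the C8 ketone without disturbing the flanking stereocentres.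

Step 3
Reactants: 4 5-O-TBDPS-1,2-O-isopropylidene-β-L-threo-pentofuranos-3-ulose; 5 tert-butyl propanoate
Product: 6 tert-butyl (2R)-2-(5-O-TBDPS-1,2-O-isopropylidene-β-L-lyxofuranos-3-C-yl)propanoate
Conditions: LiN(iPr)2, THF, −78 °C, 5; then 4, −78 °C; AcOH quench
Reagents that add atoms: none
Why: Aldol addition of the ester lithium enolate to the ketone should occur on the convex face, because the acetonide and the C4 side chain both sit on the other face, which sets C8 (tertiary OH cis to the acetonide); the bulky tert-butyl ester cannot lactonise later until it is unmasked.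

Step 4
Reactants: 6 tert-butyl (2R)-2-(5-O-TBDPS-1,2-O-isopropylidene-β-L-lyxofuranos-3-C-yl)propanoate
Product: 7 C10 primary alcohol
Conditions: Bu4NF, AcOH, THF, 0 °C to rt
Reagents that add atoms: none
Why: Fluoride-mediated desilylation, buffered with acetic acid so that the tertiary aldolate cannot undergo retro-aldol cleavage, should free the primary hydroxyl only.

Step 5
Reactants: 7 C10 primary alcohol; 8 2-(triphenyl-λ5-phosphanylidene)propanal
Product: 10 E-enal, via C10 aldehyde 9 (not isolated)
Conditions: Dess–Martin periodinane, CH2Cl2, 0 °C to rt; filtration; then 8, toluene, 60 °C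
Reagents that add atoms: none
Why: Dess–Martin oxidation followed by Wittig olefination with the formyl-stabilised ylide should give the E-trisubstituted enal (E from the stabilised ylide), which installs C10=C1, the C15 methyl and the C2 aldehyde with C2 trans to C9.

Step 6
Reactants: 11 (E)-4-methoxybut-3-en-2-one
Product: 12 (E)-1-methoxypent-1-en-3-one
Conditions: LiN(iPr)2, THF, −78 °C; MeI, DMPU, −78 to −20 °C
Reagents that add atoms: iodomethane CI
Why: Kinetic deprotonation of the vinylogous ester at its methyl group and enolate alkylation should give the ethyl ketone that carries the future C11 and its methyl.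

Step 7
Reactants: 10 E-enal; 12 (E)-1-methoxypent-1-en-3-one
Product: 14 silaketal triene, via C8-O-silyl triflate 13 (not isolated)
Conditions: iPr2Si(OTf)2, 2,6-lutidine, CH2Cl2, −78 to 0 °C; then 12, Et3N, −78 °C to rt
Reagents that add atoms: diisopropylsilyl bis(trifluoromethanesulfonate) CC(C)[Si](OS(=O)(=O)C(F)(F)F)(OS(=O)(=O)C(F)(F)F)C(C)C
Why: Two successive O-silylations at one silicon (temporary silicon connection) should first take the hindered tertiary C8 hydroxyl and then enol-silylate the ethyl ketone under silyl triflate/amine conditions, which give the Z enol ether and leave the E methoxyvinyl group intact.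

Step 8
Reactants: 14 silaketal triene
Product: 17 cyclohexenone aldehyde, via bridged cycloadduct 15 (not isolated), via β-methoxy ketone 16 (not isolated)
Conditions: toluene (5 mM), BHT, cat. 2,6-di-tert-butyl-4-methylpyridine, 100 °C; then HF·pyridine, THF, 0 °C to rt
Reagents that add atoms: none
Why: Proposed new method: on heating, the dienol ether held through O12–Si–O8 should add to the E-enal in a concerted type 2 intramolecular Diels–Alder reaction (C11 to the enal β-carbon C10, C14 to C1), after which HF cleaves both Si–O bonds and eliminates methanol from the β-methoxy ketone to give the enone; the closest known reaction types are type 2 intramolecular Diels–Alder reactions through disposable silicon tethers and thermal cycloadditions of 1-methoxy-3-silyloxy dienes with 2-methyl enals. The six-membered carbocycle closes by [4+2] cycloaddition, and the temporary eight-membered silaketal ring closes in the same event as a 1,3-bridge (bicyclo[5.3.1] system, tether endo, enol ether double bond at the bridgehead). C1 and C10 follow from the E geometry of the dienophile (C2 and C9 trans) and from the face of attack, which C9 controls: A(1,3) strain between the C15 methyl and the furanose holds H9 in the enal plane, C8 then stands perpendicular on one face, and its oxygen, cis to the side chain on the furanose, delivers the diene to that face (1S,10S). C11 (methyl cis to C9) follows from the Z enol ether and the endo tether and is re-set in step 10. The step needs regioselectivity (secured by attaching the tether at C12 and by matched polarity, nucleophilic C11 with electrophilic C10), facial selectivity (A(1,3) lock plus tether) and chemoselectivity against hetero-Diels–Alder addition to the aldehyde (no Lewis acid, high dilution).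

Step 9
Reactants: 17 cyclohexenone aldehyde
Product: 18 (2S)-vinyl carbinol
Conditions: CH2=CHMgBr (3 equiv), THF, −78 °C; aq. NH4Cl
Reagents that add atoms: vinylmagnesium bromide C=C[Mg]Br
Why: Grignard 1,2-addition to the neopentyl aldehyde should be far faster than attack on the hindered enone or the tert-butyl ester, and Felkin–Anh control at the quaternary C1 (C10 with its furanose as the large group anti to the nucleophile, C14 medium, methyl small) should give the 2S carbinol.

Step 10
Reactants: 18 (2S)-vinyl carbinol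
Product: 21 11-hydroxy enone, via tris-TMS dienol ether 19 (not isolated), via tris-TMS 11-silyloxy enone 20 (not isolated)
Conditions: TMSOTf, Et3N, CH2Cl2, −78 to 0 °C; mCPBA, hexane/CH2Cl2, −20 °C; then HF·pyridine, THF, 0 °C
Reagents that add atoms: 3-chloroperbenzoic acid OOC(=O)c1cccc(Cl)c1
Why: Rubottom oxidation: soft enolisation can only occur towards C11 (C1 is quaternary), and the peracid should epoxidise the electron-rich tetrasubstituted enol ether bond from the face anti to the adjacent C10 furanosyl group and to the C15 methyl, which sets C11 with the hydroxyl cis to H10.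

Step 11
Reactants: 21 11-hydroxy enone
Product: 22 C6 lactol
Conditions: AcOH/H2O 3:1, 65 °C
Reagents that add atoms: none
Why: Acid-catalysed ketal hydrolysis in weak aqueous acid should remove the anomeric acetonide faster than it cleaves the tert-butyl ester, unmasking C6 as a lactol and O7 as a free hydroxyl.

Step 12
Reactants: 22 C6 lactol
Product: 23 seco hexol diene
Conditions: indium powder, 1,4-dibromobut-2-yne, THF/H2O 1:1, rt
Reagents that add atoms: 1,4-dibromobut-2-yne BrCC#CCBr
Why: Barbier-type indium-mediated buta-1,3-dien-2-ylation in water should act on the aldehyde form of the lactol only, with chelation by the free α-hydroxyl (Cram chelate) giving the syn 6,7-diol (6R); the ring opening also frees O9.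

Step 13
Reactants: 23 seco hexol diene
Product: 24 6,7-O-isopropylidene derivative
Conditions: 2,2-dimethoxypropane, cat. PPTS, CH2Cl2, 0 °C to rt
Reagents that add atoms: 2,2-dimethoxypropane COC(C)(C)OC
Why: Acetonide formation should select the only vicinal pair of secondary hydroxyls (trans-dioxolane from the syn diol), masking O6 and O7 so that O9 can be capped before any lactone can form.

Step 14
Reactants: 24 6,7-O-isopropylidene derivative
Product: 25 2,9-di-O-acetate
Conditions: Ac2O, DMAP, pyridine, rt to 40 °C
Reagents that add atoms: acetic anhydride CC(=O)OC(C)=O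
Why: DMAP-catalysed acylation should acetylate the two remaining secondary alcohols (O2, O9) while the tertiary hydroxyls at C8 and C11 stay free.

Step 15
Reactants: 25 2,9-di-O-acetate
Product: 26 6,7-diol
Conditions: PPTS, MeOH, 45 °C
Reagents that add atoms: none
Why: Transketalisation to methanol under weak acid should remove the dioxolane without harming the diene, the acetates or the tert-butyl ester.

Step 16
Reactants: 26 6,7-diol
Product: 29 hydroxy butanolide, via persilylated TMS ester 27 (not isolated), via seco acid 28 (not isolated)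
Conditions: TMSOTf, 2,6-lutidine, CH2Cl2, 0 °C; then aq. citric acid, THF, rt; then cat. DBU, CH2Cl2, rt
Reagents that add atoms: none
Why: Silyl triflate-mediated cleavage of the tert-butyl ester (non-protic, so the diene is spared) and mild aqueous acid should give the seco acid, which lactonises to the five-membered ring at O7 rather than the six-membered ring at O6 (O9 is blocked as acetate); DBU then equilibrates C17 to the more stable epimer with the methyl trans to the C9 branch.

Step 17
Reactants: 29 hydroxy butanolide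
Product: 31 seco chloride, via C6 mesylate 30 (not isolated)
Conditions: MsCl, 2,4,6-collidine, LiCl, DMF, 0 °C
Reagents that add atoms: lithium chloride [Li+].[Cl-]
Why: Collington–Meyers allylic chlorination: the only secondary alcohol is mesylated and displaced by chloride in an SN2 reaction with inversion (6R alcohol to 6S chloride), ionisation being disfavoured by the oxygen on C7.

Step 18
Reactants: 31 seco chloride
Product: 32 target
Conditions: second-generation Hoveyda–Grubbs catalyst RuCl2(H2IMes)(=CH–C6H4-2-OiPr) (15 mol %), toluene (1 mM), 80 °C, argon sparge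
Reagents that add atoms: none
Why: Ring-closing olefin metathesis between the two monosubstituted vinyl groups (C3 and C4) should close the ten-membered ring, the ring size enforcing the Z alkene and the 1,1-disubstituted C5=C16 bond being too hindered to compete.

**Compound list**

1 | L-arabinose (open-chain form drawn) | O=C[C@H](O)[C@@H](O)[C@@H](O)CO | starting material
2 | 5-O-TBDPS-L-arabinofuranose (anomers) | CC(C)(C)[Si](OC[C@@H]1OC(O)[C@H](O)[C@H]1O)(c1ccccc1)c1ccccc1 | intermediate
3 | 5-O-TBDPS-1,2-O-isopropylidene-β-L-arabinofuranose | CC(C)(C)[Si](OC[C@@H]1O[C@@H]2OC(C)(C)O[C@@H]2[C@H]1O)(c1ccccc1)c1ccccc1 | intermediate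
4 | 5-O-TBDPS-1,2-O-isopropylidene-β-L-threo-pentofuranos-3-ulose | CC(C)(C)[Si](OC[C@@H]1O[C@@H]2OC(C)(C)O[C@@H]2C1=O)(c1ccccc1)c1ccccc1 | intermediate
5 | tert-butyl propanoate | CCC(=O)OC(C)(C)C | starting material
6 | tert-butyl (2R)-2-(5-O-TBDPS-1,2-O-isopropylidene-β-L-lyxofuranos-3-C-yl)propanoate (tertiary OH cis to the acetonide) | CC(C)(C)[Si](OC[C@@H]1O[C@@H]2OC(C)(C)O[C@@H]2[C@@]1(O)[C@@H](C)C(=O)OC(C)(C)C)(c1ccccc1)c1ccccc1 | intermediate
7 | C10 primary alcohol (6 without the silyl group) | OC[C@@H]1O[C@@H]2OC(C)(C)O[C@@H]2[C@@]1(O)[C@@H](C)C(=O)OC(C)(C)C | intermediate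
8 | 2-(triphenyl-λ5-phosphanylidene)propanal | CC(C=O)=P(c1ccccc1)(c1ccccc1)c1ccccc1 | starting material
9 | C10 aldehyde (pentodialdofuranose) | O=C[C@@H]1O[C@@H]2OC(C)(C)O[C@@H]2[C@@]1(O)[C@@H](C)C(=O)OC(C)(C)C | intermediate
10 | E-enal (C10=C1(CH3)–C2HO on sugar C4) | O=C/C(C)=C/[C@@H]1O[C@@H]2OC(C)(C)O[C@@H]2[C@@]1(O)[C@@H](C)C(=O)OC(C)(C)C | intermediate
11 | (E)-4-methoxybut-3-en-2-one | CC(=O)/C=C/OC | starting material
12 | (E)-1-methoxypent-1-en-3-one | CCC(=O)/C=C/OC | intermediate
13 | C8-O-(diisopropyl)(triflyloxy)silyl ether of 10 | O=C/C(C)=C/[C@@H]1O[C@@H]2OC(C)(C)O[C@@H]2[C@@]1(O[Si](C(C)C)(C(C)C)OS(=O)(=O)C(F)(F)F)[C@@H](C)C(=O)OC(C)(C)C | intermediate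
14 | silaketal triene (O8–Si(iPr)2–O12; 1E,3Z-dienol ether; E-enal) | O=C/C(C)=C/[C@@H]1O[C@@H]2OC(C)(C)O[C@@H]2[C@@]1(O[Si](C(C)C)(C(C)C)O/C(=C\C)/C=C/OC)[C@@H](C)C(=O)OC(C)(C)C | intermediate
15 | bridged cycloadduct (silaketal still in place) | O=C[C@@]1(C)[C@H](OC)C=C2[C@H](C)[C@@H]1[C@@H]3O[C@@H]4OC(C)(C)O[C@@H]4[C@@]3(O[Si](C(C)C)(C(C)C)O2)[C@@H](C)C(=O)OC(C)(C)C | intermediate
16 | β-methoxy ketone | O=C[C@@]1(C)[C@H](OC)CC(=O)[C@H](C)[C@@H]1[C@@H]2O[C@@H]3OC(C)(C)O[C@@H]3[C@@]2(O)[C@@H](C)C(=O)OC(C)(C)C | intermediate
17 | cyclohexenone aldehyde (1S,10S) | O=C[C@@]1(C)C=CC(=O)[C@H](C)[C@@H]1[C@@H]2O[C@@H]3OC(C)(C)O[C@@H]3[C@@]2(O)[C@@H](C)C(=O)OC(C)(C)C | intermediate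
18 | (2S)-vinyl carbinol | C=C[C@H](O)[C@@]1(C)C=CC(=O)[C@H](C)[C@@H]1[C@@H]2O[C@@H]3OC(C)(C)O[C@@H]3[C@@]2(O)[C@@H](C)C(=O)OC(C)(C)C | intermediate
19 | tris-TMS dienol ether | C=C[C@H](O[Si](C)(C)C)[C@@]1(C)C=CC(O[Si](C)(C)C)=C(C)[C@@H]1[C@@H]2O[C@@H]3OC(C)(C)O[C@@H]3[C@@]2(O[Si](C)(C)C)[C@@H](C)C(=O)OC(C)(C)C | intermediate
20 | tris-TMS 11-silyloxy enone | C=C[C@H](O[Si](C)(C)C)[C@@]1(C)C=CC(=O)[C@@](C)(O[Si](C)(C)C)[C@@H]1[C@@H]2O[C@@H]3OC(C)(C)O[C@@H]3[C@@]2(O[Si](C)(C)C)[C@@H](C)C(=O)OC(C)(C)C | intermediate
21 | 11-hydroxy enone (2,8,11-triol) | C=C[C@H](O)[C@@]1(C)C=CC(=O)[C@@](C)(O)[C@@H]1[C@@H]2O[C@@H]3OC(C)(C)O[C@@H]3[C@@]2(O)[C@@H](C)C(=O)OC(C)(C)C | intermediate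
22 | C6 lactol (furanose hemiacetal, anomers) | C=C[C@H](O)[C@@]1(C)C=CC(=O)[C@@](C)(O)[C@@H]1[C@@H]2OC(O)[C@H](O)[C@@]2(O)[C@@H](C)C(=O)OC(C)(C)C | intermediate
23 | seco hexol diene (6R, buta-1,3-dien-2-yl on C6) | C=C[C@H](O)[C@@]1(C)C=CC(=O)[C@@](C)(O)[C@@H]1[C@H](O)[C@](O)([C@@H](C)C(=O)OC(C)(C)C)[C@@H](O)[C@H](O)C(=C)C=C | intermediate
24 | 6,7-O-isopropylidene derivative | C=C[C@H](O)[C@@]1(C)C=CC(=O)[C@@](C)(O)[C@@H]1[C@H](O)[C@](O)([C@@H](C)C(=O)OC(C)(C)C)[C@H]2OC(C)(C)O[C@@H]2C(=C)C=C | intermediate
25 | 2,9-di-O-acetate of 24 | C=C[C@H](OC(C)=O)[C@@]1(C)C=CC(=O)[C@@](C)(O)[C@@H]1[C@H](OC(C)=O)[C@](O)([C@@H](C)C(=O)OC(C)(C)C)[C@H]2OC(C)(C)O[C@@H]2C(=C)C=C | intermediate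
26 | 6,7-diol 2,9-diacetate | C=C[C@H](OC(C)=O)[C@@]1(C)C=CC(=O)[C@@](C)(O)[C@@H]1[C@H](OC(C)=O)[C@](O)([C@@H](C)C(=O)OC(C)(C)C)[C@@H](O)[C@H](O)C(=C)C=C | intermediate
27 | persilylated TMS ester | C=C[C@H](OC(C)=O)[C@@]1(C)C=CC(=O)[C@@](C)(O[Si](C)(C)C)[C@@H]1[C@H](OC(C)=O)[C@](O[Si](C)(C)C)([C@@H](C)C(=O)O[Si](C)(C)C)[C@@H](O[Si](C)(C)C)[C@H](O[Si](C)(C)C)C(=C)C=C | intermediate
28 | seco acid | C=C[C@H](OC(C)=O)[C@@]1(C)C=CC(=O)[C@@](C)(O)[C@@H]1[C@H](OC(C)=O)[C@](O)([C@@H](C)C(O)=O)[C@@H](O)[C@H](O)C(=C)C=C | intermediate
29 | hydroxy butanolide (6R alcohol) | C=C[C@H](OC(C)=O)[C@@]1(C)C=CC(=O)[C@@](C)(O)[C@@H]1[C@H](OC(C)=O)[C@]2(O)[C@@H](C)C(=O)O[C@H]2[C@H](O)C(=C)C=C | intermediate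
30 | C6 mesylate | C=C[C@H](OC(C)=O)[C@@]1(C)C=CC(=O)[C@@](C)(O)[C@@H]1[C@H](OC(C)=O)[C@]2(O)[C@@H](C)C(=O)O[C@H]2[C@H](OS(C)(=O)=O)C(=C)C=C | intermediate
31 | seco chloride (6S) | C=C[C@H](OC(C)=O)[C@@]1(C)C=CC(=O)[C@@](C)(O)[C@@H]1[C@H](OC(C)=O)[C@]2(O)[C@@H](C)C(=O)O[C@H]2[C@@H](Cl)C(=C)C=C | intermediate
32 | CNP0188317.1 | C=C1/C=C\[C@H](OC(C)=O)[C@@]2(C)C=CC(=O)[C@@](C)(O)[C@@H]2[C@H](OC(C)=O)[C@]2(O)[C@@H](C)C(=O)O[C@H]2[C@H]1Cl | target

**Step count and risks**

Total step count: 18. Longest linear sequence: 17 steps (steps 1–5 and 7–18, from L-arabinose); step 6 is a one-step branch.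

The three steps most likely to fail:

1. Step 8 (Proposed new method). The bridged transition state may be too strained, so that the silaketal is lost by hydrolysis or desilylative Michael addition before it cyclises, or the rotamer with O9 in the enal plane may compete and erode facial control.

2. Step 18. Ring closure may lose to oligomerisation or to ring opening by ethene, and the allylic chloride may ionise or eliminate at the temperature required. The fallback sets out from 29 and comes back at 32: the ring is closed before the chlorine is introduced. Metathesis of the hydroxy lactone 29 with the same catalyst at lower temperature, the free allylic hydroxyl being tolerated by the ruthenium carbene, should give the macrocyclic 6R alcohol F1. The chloride is then set on the ring through the macrocyclic mesylate F2 (MsCl, collidine, LiCl), where peripheral SN2 attack inverts C6 and allylic transposition would have to create a strained endocyclic alkene.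

3. Step 12. Addition may proceed with poor chelation control, giving C6 epimers, or the organoindium may attack the enone or stall before the second, diene-forming insertion. The fallback sets out from 22 and comes back at 23 in two known reactions. Ethynylmagnesium bromide HC≡CMgBr (excess, THF, −40 °C) should add to the magnesium-chelated aldehyde form of the lactol, syn to O7, to give the propargylic hexol F3. Cross enyne metathesis with ethene (second-generation Grubbs catalyst RuCl2(=CHPh)(PCy3)(H2IMes), ethene 1 atm, CH2Cl2, 40 °C) then turns the terminal alkyne into the 2-substituted buta-1,3-diene 23.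

**Further compounds**

F1 | step 18 | macrocyclic 6R alcohol (deschloro-6-hydroxy macrocycle) | C=C1/C=C\[C@H](OC(C)=O)[C@@]2(C)C=CC(=O)[C@@](C)(O)[C@@H]2[C@H](OC(C)=O)[C@]2(O)[C@@H](C)C(=O)O[C@H]2[C@@H]1O
F2 | step 18 | macrocyclic C6 mesylate | C=C1/C=C\[C@H](OC(C)=O)[C@@]2(C)C=CC(=O)[C@@](C)(O)[C@@H]2[C@H](OC(C)=O)[C@]2(O)[C@@H](C)C(=O)O[C@H]2[C@@H]1OS(C)(=O)=O
F3 | step 12 | propargylic hexol (6R, ethynyl on C6) | C=C[C@H](O)[C@@]1(C)C=CC(=O)[C@@](C)(O)[C@@H]1[C@H](O)[C@](O)([C@@H](C)C(=O)OC(C)(C)C)[C@@H](O)[C@H](O)C#C
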